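**Plan**

Locants: ring A is the guaiacyl ring, C7 the benzylic carbinol carbon, C8 the ether-bearing carbon, C9 the CH2OH carbon; ring B is the dimethoxyphenyl ring and C4' its oxygen-bearing carbon.
Retrosynthesis: the O–C4' aryl ether bond is cut first (from the aryl side). Next comes the C7–O bond of a benzyl ether (back to a trans-epoxide), then the epoxide C–O bonds (back to an E-alkene), then C7=C8 (back to the ring A aldehyde). The ring B CH2OH is traced to a tert-butyl ester.
Forward: the C7–C8–C9 chain is grown on ring A by olefination, epoxidised and opened to the erythro carbinol, and only then joined to ring B. No ring is formed; both arenes are bought.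
Enabling feature: the one oxygen linking the halves sits on secondary C8 (between benzylic C7 and C9) and on C4' of ring B (between methoxy-bearing C3' and C5'). Attaching C4' to the existing C8 oxygen therefore disturbs no bond at C7 or C8.
Stereochemistry: Sharpless epoxidation with L-(+)-diisopropyl tartrate sets C7 and C8 (both S). SN2 opening at C7 inverts it to R, giving (7R,8S) erythro; no later step breaks a bond at either centre.

Key step: step 7

Remark: ring B is carried as a tert-butyl ester, because a methyl ester could exchange with the C8 alkoxide under the coupling conditions and the released methanol would be arylated. 4-Bromo-3,5-dimethoxybenzoic acid is taken as commercial.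

Step 1
Reactants: 1 4-(benzyloxy)-3-methoxybenzaldehyde; 2 triethyl phosphonoacetate
Product: 3 ethyl (E)-3-[4-(benzyloxy)-3-methoxyphenyl]prop-2-enoate
Conditions: NaH, THF, 0 °C to rt
Reagents that add atoms: none
Why: Horner–Wadsworth–Emmons olefination of an aromatic aldehyde with a stabilised phosphonate anion should give the E-enoate almost exclusively, fixing the alkene geometry that the epoxidation later turns into relative configuration.

Step 2
Reactants: 3 ethyl (E)-3-[4-(benzyloxy)-3-methoxyphenyl]prop-2-enoate
Product: 5 (E)-3-[4-(benzyloxy)-3-methoxyphenyl]prop-2-en-1-ol, via (E)-4-benzyloxy-3-methoxycinnamaldehyde 4 (not isolated)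
Conditions: i-Bu2AlH (2.5 equiv), CH2Cl2, −78 to 0 °C; aq. potassium sodium tartrate
Reagents that add atoms: none
Why: hydride reduction of an enoate by i-Bu2AlH proceeds by 1,2-addition through the enal to the allylic alcohol and leaves the alkene and the aryl benzyl ether untouched.

Step 3
Reactants: 5 (E)-3-[4-(benzyloxy)-3-methoxyphenyl]prop-2-en-1-ol
Product: 6 [(2S,3S)-3-[4-(benzyloxy)-3-methoxyphenyl]oxiran-2-yl]methanol
Conditions: Ti(OiPr)4 (10 mol %), L-(+)-diisopropyl tartrate (14 mol %), t-BuOOH (2 equiv, isooctane), 4 Å molecular sieves, CH2Cl2, −25 °C; then aq. NaOH/NaCl, 0 °C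
Reagents that add atoms: tert-butyl hydroperoxide, CC(C)(C)OO
Why: Sharpless asymmetric epoxidation: the titanium L-(+)-tartrate complex binds the allylic alcohol and delivers the peroxide oxygen to the alkene face that gives the trans (2S,3S)-epoxide, setting C7 and C8 together, while the low catalyst loading and basic quench limit opening of the electron-rich aryl epoxide.

Step 4
Reactants: 6 [(2S,3S)-3-[4-(benzyloxy)-3-methoxyphenyl]oxiran-2-yl]methanol
Product: 7 (2S,3S)-2-[(benzyloxy)methyl]-3-[4-(benzyloxy)-3-methoxyphenyl]oxirane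
Conditions: NaH, BnBr, Bu4NI (cat.), THF, 0 °C to rt
Reagents that add atoms: benzyl bromide, BrCc1ccccc1
Why: Williamson etherification of the primary alkoxide in an aprotic solvent is faster than Payne rearrangement, so the epoxide and both stereocentres should pass through unchanged.

Step 5
Reactants: 7 (2S,3S)-2-[(benzyloxy)methyl]-3-[4-(benzyloxy)-3-methoxyphenyl]oxirane; 8 benzyl alcohol
Product: 9 (1R,2S)-1,3-bis(benzyloxy)-1-[4-(benzyloxy)-3-methoxyphenyl]propan-2-ol (erythro)
Conditions: NaOBn (0.3 equiv), BnOH (solvent), 90 °C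
Reagents that add atoms: none
Why: alkoxide opening of an epoxide by an SN2 path: benzyl oxide attacks C7, which is benzylic and remote from the deactivating C9 oxygen, anti to the epoxide oxygen, so C7 inverts from S to R while C8 keeps its oxygen and configuration, and without acid the electron-rich benzylic carbon cannot ionise and scramble.

Step 6
Reactants: 10 4-bromo-3,5-dimethoxybenzoic acid
Product: 11 tert-butyl 4-bromo-3,5-dimethoxybenzoate
Conditions: t-BuOC(=NH)CCl3 (2 equiv), CH2Cl2–cyclohexane, rt
Reagents that add atoms: tert-butyl 2,2,2-trichloroacetimidate, CC(C)(C)OC(=N)C(Cl)(Cl)Cl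
Why: imidate esterification: the carboxylic acid protonates the trichloroacetimidate, the tert-butyl group is transferred to the carboxylate and neutral trichloroacetamide leaves, under conditions to which the aryl bromide and methyl ethers are inert.

Step 7
Reactants: 9 (1R,2S)-1,3-bis(benzyloxy)-1-[4-(benzyloxy)-3-methoxyphenyl]propan-2-ol; 11 tert-butyl 4-bromo-3,5-dimethoxybenzoate
Product: 12 tert-butyl 4-{[(1R,2S)-1,3-bis(benzyloxy)-1-[4-(benzyloxy)-3-methoxyphenyl]propan-2-yl]oxy}-3,5-dimethoxybenzoate
Conditions: CuI (20 mol %), 3,4,7,8-tetramethyl-1,10-phenanthroline (40 mol %), Cs2CO3 (2.5 equiv), 11 (2.5 equiv), 4 Å molecular sieves, toluene, 120 °C, sealed tube, Ar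
Reagents that add atoms: none
Why: Cs2CO3 and phenanthroline-ligated CuI turn the C8 hydroxyl into a monovalent copper alkoxide, the C4'–Br bond of 11 adds to it to give a trivalent copper aryl alkoxide, and reductive elimination forms the O–C4' bond and returns monovalent copper. The closest known reaction type is the Ullmann-type copper-catalysed etherification of secondary alcohols with aryl bromides and iodides under phenanthroline ligands, which is also known for ortho-substituted halides. No ring is closed and no stereocentre is created; C7 (R) and C8 (S) are retained because no bond to either carbon is broken and neither C–H is acidic towards carbonate. The step needs chemoselective O-arylation of a hindered carbinol: C8–OH is the only free hydroxyl in 9, the para ester eases C–Br activation, the two ortho methoxy oxygens can hold copper beside that bond, and the tert-butyl ester resists attack by the alkoxide. The bromide is used in excess because 9 is the valuable partner, and a copper alkoxide is far less prone to beta-hydride loss than a palladium alkoxide would be.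

Step 8
Reactants: 12 tert-butyl 4-{[(1R,2S)-1,3-bis(benzyloxy)-1-[4-(benzyloxy)-3-methoxyphenyl]propan-2-yl]oxy}-3,5-dimethoxybenzoate
Product: 14 (4-{[(1R,2S)-1,3-bis(benzyloxy)-1-[4-(benzyloxy)-3-methoxyphenyl]propan-2-yl]oxy}-3,5-dimethoxyphenyl)methanol, via the ring B benzaldehyde 13 (not isolated)
Conditions: LiAlH4, THF, 0 °C to rt; aq. potassium sodium tartrate
Reagents that add atoms: none
Why: LiAlH4 reduction of a benzoate ester runs through the aldehyde to the benzylic alcohol, while benzyl and aryl ethers are inert to hydride and no stereocentre is involved.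

Step 9
Reactants: 14 (4-{[(1R,2S)-1,3-bis(benzyloxy)-1-[4-(benzyloxy)-3-methoxyphenyl]propan-2-yl]oxy}-3,5-dimethoxyphenyl)methanol
Product: 15 (1R,2S)-1-(4-hydroxy-3-methoxyphenyl)-2-[4-(hydroxymethyl)-2,6-dimethoxyphenoxy]propane-1,3-diol
Conditions: H2 (1 atm), 10% Pd/C, EtOAc–EtOH, rt, stopped at full debenzylation
Reagents that add atoms: none
Why: catalytic hydrogenolysis of benzyl ethers: the three unhindered O–CH2Ph bonds should be cleaved on palladium at 1 atm in a neutral solvent well before the hindered secondary C7–O bond or the ring B CH2–OH bond reacts, so both benzylic alcohols and the C7 configuration survive.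

**Compound list**

1 | 4-(benzyloxy)-3-methoxybenzaldehyde | COc1cc(C=O)ccc1OCc1ccccc1 | starting material
2 | triethyl phosphonoacetate | CCOC(=O)CP(=O)(OCC)OCC | starting material
3 | ethyl (E)-3-[4-(benzyloxy)-3-methoxyphenyl]prop-2-enoate | CCOC(=O)/C=C/c1ccc(OCc2ccccc2)c(OC)c1 | intermediate
4 | (E)-3-[4-(benzyloxy)-3-methoxyphenyl]prop-2-enal (not isolated) | O=C/C=C/c1ccc(OCc2ccccc2)c(OC)c1 | intermediate
5 | (E)-3-[4-(benzyloxy)-3-methoxyphenyl]prop-2-en-1-ol | OC/C=C/c1ccc(OCc2ccccc2)c(OC)c1 | intermediate
6 | [(2S,3S)-3-[4-(benzyloxy)-3-methoxyphenyl]oxiran-2-yl]methanol | OC[C@@H]1O[C@H]1c1ccc(OCc2ccccc2)c(OC)c1 | intermediate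
7 | (2S,3S)-2-[(benzyloxy)methyl]-3-[4-(benzyloxy)-3-methoxyphenyl]oxirane | C(OC[C@@H]1O[C@H]1c1ccc(OCc2ccccc2)c(OC)c1)c1ccccc1 | intermediate
8 | benzyl alcohol | OCc1ccccc1 | starting material
9 | (1R,2S)-1,3-bis(benzyloxy)-1-[4-(benzyloxy)-3-methoxyphenyl]propan-2-ol | COc1cc([C@@H](OCc2ccccc2)[C@H](COCc2ccccc2)O)ccc1OCc1ccccc1 | intermediate
10 | 4-bromo-3,5-dimethoxybenzoic acid | OC(=O)c1cc(OC)c(Br)c(OC)c1 | starting material
11 | tert-butyl 4-bromo-3,5-dimethoxybenzoate | CC(C)(C)OC(=O)c1cc(OC)c(Br)c(OC)c1 | intermediate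
12 | tert-butyl 4-{[(1R,2S)-1,3-bis(benzyloxy)-1-[4-(benzyloxy)-3-methoxyphenyl]propan-2-yl]oxy}-3,5-dimethoxybenzoate | COc1cc([C@@H](OCc2ccccc2)[C@H](COCc2ccccc2)Oc2c(OC)cc(C(=O)OC(C)(C)C)cc2OC)ccc1OCc1ccccc1 | intermediate
13 | 4-{[(1R,2S)-1,3-bis(benzyloxy)-1-[4-(benzyloxy)-3-methoxyphenyl]propan-2-yl]oxy}-3,5-dimethoxybenzaldehyde (not isolated) | COc1cc([C@@H](OCc2ccccc2)[C@H](COCc2ccccc2)Oc2c(OC)cc(C=O)cc2OC)ccc1OCc1ccccc1 | intermediate
14 | (4-{[(1R,2S)-1,3-bis(benzyloxy)-1-[4-(benzyloxy)-3-methoxyphenyl]propan-2-yl]oxy}-3,5-dimethoxyphenyl)methanol | COc1cc([C@@H](OCc2ccccc2)[C@H](COCc2ccccc2)Oc2c(OC)cc(CO)cc2OC)ccc1OCc1ccccc1 | intermediate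
15 | (1R,2S)-1-(4-hydroxy-3-methoxyphenyl)-2-[4-(hydroxymethyl)-2,6-dimethoxyphenoxy]propane-1,3-diol | COc1cc([C@@H](O)[C@H](CO)Oc2c(OC)cc(CO)cc2OC)ccc1O | target

Total step count: 9. Longest linear sequence: 8 steps (steps 1 to 5 and 7 to 9, from 1 to 15); step 6 is a one-step side branch.

**Steps most likely to fail**

Step 7 (key coupling). Activation of the C4'–Br bond and transfer of the bulky alkoxide may both be slowed by the two ortho methoxy groups and by the branching at C7 and C9. Debromination of 11 and recovery of 9 would then outrun ether formation. The fallback makes the ether from the alkyl side by double inversion and sets out from 9. A Mitsunobu reaction with 4-nitrobenzoic acid (PPh3, DIAD, THF) would invert C8 and give (1R,2R)-1,3-bis(benzyloxy)-1-[4-(benzyloxy)-3-methoxyphenyl]propan-2-yl 4-nitrobenzoate F1. Methanolysis (K2CO3, MeOH) would free the threo alcohol (1R,2R)-1,3-bis(benzyloxy)-1-[4-(benzyloxy)-3-methoxyphenyl]propan-2-ol F2. A second Mitsunobu reaction with methyl 4-hydroxy-3,5-dimethoxybenzoate (PPh3, DIAD, toluene) would invert C8 again and give methyl 4-{[(1R,2S)-1,3-bis(benzyloxy)-1-[4-(benzyloxy)-3-methoxyphenyl]propan-2-yl]oxy}-3,5-dimethoxybenzoate F3. LiAlH4 reduction of F3 gives 14, where the route is rejoined.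

Step 5 (epoxide opening). Opening at a doubly secondary epoxide may be slow enough that the product alkoxide adds to unreacted epoxide, or some attack may occur at C8. The fallback uses chelate-directed opening of the free epoxy alcohol and sets out from 6. Ti(OBn)4, made from Ti(OiPr)4 and BnOH with removal of isopropanol, would bind the epoxy alcoholate and deliver benzyl oxide to C7 with inversion (the C3-selective opening of 2,3-epoxy alcohols). This gives (2S,3R)-3-(benzyloxy)-3-[4-(benzyloxy)-3-methoxyphenyl]propane-1,2-diol F4. Its dibutylstannylene acetal (Bu2SnO, toluene, reflux) would then be benzylated at the primary C9 oxygen only (BnBr, CsF, DMF), giving 9.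

Step 3 (asymmetric epoxidation). The electron-rich aryl epoxide may be opened at C7 by isopropanol, tartrate or water under titanium Lewis acidity or during work-up, with loss of material and of enantiomeric purity. The fallback epoxidises under buffered basic conditions and sets out from 5. O-Benzylation (NaH, BnBr, THF) gives 1-(benzyloxy)-4-[(E)-3-(benzyloxy)prop-1-en-1-yl]-2-methoxybenzene F5. Shi epoxidation of F5 then uses the enantiomer of the fructose-derived ketone (made from L-sorbose), KHSO5, K2CO3 and Bu4NHSO4 in MeCN–dimethoxymethane–aqueous buffer at about pH 10.5 and 0 °C. The D-series ketone gives (R,R)-epoxides from trans-alkenes, so its enantiomer should give the (2S,3S)-epoxide 7 directly.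

**Further compounds**

F1 | step 7 | (1R,2R)-1,3-bis(benzyloxy)-1-[4-(benzyloxy)-3-methoxyphenyl]propan-2-yl 4-nitrobenzoate | COc1cc([C@@H](OCc2ccccc2)[C@@H](COCc2ccccc2)OC(=O)c2ccc([N+](=O)[O-])cc2)ccc1OCc1ccccc1
F2 | step 7 | (1R,2R)-1,3-bis(benzyloxy)-1-[4-(benzyloxy)-3-methoxyphenyl]propan-2-ol | COc1cc([C@@H](OCc2ccccc2)[C@@H](COCc2ccccc2)O)ccc1OCc1ccccc1
F3 | step 7 | methyl 4-{[(1R,2S)-1,3-bis(benzyloxy)-1-[4-(benzyloxy)-3-methoxyphenyl]propan-2-yl]oxy}-3,5-dimethoxybenzoate | COc1cc([C@@H](OCc2ccccc2)[C@H](COCc2ccccc2)Oc2c(OC)cc(C(=O)OC)cc2OC)ccc1OCc1ccccc1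
F4 | step 5 | (2S,3R)-3-(benzyloxy)-3-[4-(benzyloxy)-3-methoxyphenyl]propane-1,2-diol | COc1cc([C@@H](OCc2ccccc2)[C@H](CO)O)ccc1OCc1ccccc1
F5 | step 3 | 1-(benzyloxy)-4-[(E)-3-(benzyloxy)prop-1-en-1-yl]-2-methoxybenzene | COc1cc(/C=C/COCc2ccccc2)ccc1OCc1ccccc1
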